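Ring numbering used below (cyclohexa-2,4-dien-1-one): C1 ring C=O, C2 acyl-bearing, C3/C5 enol carbons, C4 carries the CH2–cyclopentyl arm, C6 quaternary (Me, prenyl).
Cut 1: the C4–CH2 bond; forward it is made last, by reductive alkylation of the β-triketone with a cyclopentanecarbaldehyde.
Cut 2: C2 leaves the ring with its 2-methylbutanoyl group as an acyl-diazomethane (bonds C1–C2 and C2–C3), leaving a five-membered 4-methoxycyclopent-4-ene-1,3-dione. The enabling feature is that C2 is an acyl-substituted carbon between two ring C–O carbons (a 2-acyl-1,3-dione), the pattern left by insertion of a diazo carbon into a C(=O)–C(OMe)= bond.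
C6 is stereogenic only because C1 and C5 lead to different neighbours. It is set on the symmetric five-membered dione by CBS desymmetrisation and is a spectator afterwards; the ring expansion turns "carbonyl next to C–OMe" into "carbonyl next to C-acyl".
Forward order: 2-methylcyclopentane-1,3-dione → prenylation → desymmetrising reduction → α-oxygenation and oxidation to the trione enol → O-methylation → ring expansion (six-membered ring and acyl group together) → hydrolysis → attachment of the arm.
Arm and acyl group: the cyclopentane is closed from (S)-limonene (ozonolysis, aldol condensation); the limonene centre directs an anti epoxidation and an SN2 hydride opening sets the CH carbon. The acyl stereocentre comes with (R)-2-methylbutanoic acid.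

Key step: step 8

Remark: (R)-2-methylbutanoic acid and (S)-(−)-limonene are taken as commercial; enolised di- and triketones are drawn in one tautomer, so the CIP letter of the quaternary carbon changes with tautomer and ring size although its geometry is fixed from the desymmetrisation on.

Step 1
Reactants: 1 2-methylcyclopentane-1,3-dione; 2 1-bromo-3-methylbut-2-ene (prenyl bromide)
Product: 3 2-methyl-2-(3-methylbut-2-en-1-yl)cyclopentane-1,3-dione
Conditions: 1 M NaOH (aq), rt
Reagents that add atoms: none
Why: Enolate C-alkylation (SN2 on the primary allylic bromide in water, which favours C- over O-alkylation of the 2-methyl-1,3-dione) gives the achiral 2,2-disubstituted dione; no stereocentre is formed.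

Step 2
Reactants: 3 2-methyl-2-(3-methylbut-2-en-1-yl)cyclopentane-1,3-dione
Product: 4 (2R,3R)-3-hydroxy-2-methyl-2-(3-methylbut-2-en-1-yl)cyclopentan-1-one
Conditions: (S)-Me-CBS (0.2 equiv), catecholborane (1.2 equiv), toluene, −78 °C; neutral work-up, chromatography
Reagents that add atoms: none
Why: Corey–Bakshi–Shibata reduction desymmetrises the Cs-symmetric dione: the catalyst sets the carbinol carbon as R, hydride should enter on the ring face of the smaller methyl group so that OH ends cis to prenyl, and this pairing fixes the quaternary carbon as R (the 2S,3R minor diastereomer is removed on silica).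

Step 3
Reactants: 4 (2R,3R)-3-hydroxy-2-methyl-2-(3-methylbut-2-en-1-yl)cyclopentan-1-one
Product: 5 (2R,3R)-2-methyl-2-(3-methylbut-2-en-1-yl)-3-(triethylsilyloxy)cyclopentan-1-one
Conditions: TESCl, imidazole, DMF, 0 °C → rt
Reagents that add atoms: chlorotriethylsilane, CC[Si](Cl)(CC)CC
Why: Silyl ether formation; it keeps the later base step from forming the free alkoxide, whose retro-aldol opening would erase the quaternary stereocentre.

Step 4
Reactants: 5 (2R,3R)-2-methyl-2-(3-methylbut-2-en-1-yl)-3-(triethylsilyloxy)cyclopentan-1-one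
Product: 7 (2R,3R)-3,5-dihydroxy-2-methyl-2-(3-methylbut-2-en-1-yl)cyclopentan-1-one (C5 epimers), via 5-hydroxy ketone TES ether 6 (not isolated)
Conditions: KHMDS, THF, −78 °C; 3-phenyl-2-(phenylsulfonyl)oxaziridine; then 1 M HCl, THF, rt
Reagents that add atoms: 3-phenyl-2-(phenylsulfonyl)oxaziridine (Davis reagent), O=S(=O)(c1ccccc1)N1OC1c1ccccc1
Why: Davis enolate hydroxylation: the ketone can enolise only toward C5 because C2 is quaternary, the potassium enolate accepts oxygen from the N-sulfonyloxaziridine without touching the prenyl alkene, and the acid work-up cleaves the TES ether; the C5 configuration is of no consequence.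

Step 5
Reactants: 7 (2R,3R)-3,5-dihydroxy-2-methyl-2-(3-methylbut-2-en-1-yl)cyclopentan-1-one
Product: 8 (2R)-4-hydroxy-2-methyl-2-(3-methylbut-2-en-1-yl)cyclopent-4-ene-1,3-dione (enol of the 1,2,4-trione)
Conditions: Dess–Martin periodinane (3 equiv), CH2Cl2, rt
Reagents that add atoms: none
Why: Dess–Martin oxidation of both secondary alcohols gives the cyclopentane-1,2,4-trione, which should rest as the enol 8; the quaternary carbon stays stereogenic in every tautomer because one neighbouring carbonyl is flanked by C–O and the other by C–H.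

Step 6
Reactants: 8 (2R)-4-hydroxy-2-methyl-2-(3-methylbut-2-en-1-yl)cyclopent-4-ene-1,3-dione
Product: 9 (2R)-4-methoxy-2-methyl-2-(3-methylbut-2-en-1-yl)cyclopent-4-ene-1,3-dione
Conditions: TMSCHN2, toluene/MeOH, 0 °C
Reagents that add atoms: trimethylsilyldiazomethane, C[Si](C)(C)C=[N+]=[N-]
Why: O-Methylation of the acidic enol with the diazomethane surrogate; the enol proton sits on the C4 oxygen (the other enol would be a vicinal dione) and this oxygen is also the less hindered one, so the 4-methoxy isomer is expected.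

Step 7
Reactants: 10 (R)-2-methylbutanoic acid
Product: 12 (R)-1-diazo-3-methylpentan-2-one, via (R)-2-methylbutanoyl chloride 11 (not isolated)
Conditions: (COCl)2, cat. DMF, CH2Cl2, 0 °C → rt; then TMSCHN2 (2 equiv), THF/MeCN, 0 °C
Reagents that add atoms: oxalyl chloride, O=C(Cl)C(=O)Cl (Cl of 11 only); trimethylsilyldiazomethane, C[Si](C)(C)C=[N+]=[N-]
Why: Acid chloride formation followed by acylation of trimethylsilyldiazomethane (Arndt–Eistert-type diazoketone synthesis); no amine base is present, so the α-stereocentre brought in with 10 is not exposed to ketene formation.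

Step 8
Reactants: 9 (2R)-4-methoxy-2-methyl-2-(3-methylbut-2-en-1-yl)cyclopent-4-ene-1,3-dione; 12 (R)-1-diazo-3-methylpentan-2-one
Product: 13 (6S)-5-hydroxy-3-methoxy-6-methyl-4-[(2R)-2-methylbutanoyl]-6-(3-methylbut-2-en-1-yl)cyclohexa-2,4-dien-1-one
Conditions: Sc(OTf)3 (20 mol %), CH2Cl2, −20 °C → rt, slow addition of 12 (1.2 equiv)
Reagents that add atoms: none
Why: Proposed new method: Sc(OTf)3 should chelate the C3 carbonyl of 9 together with the neighbouring methoxy oxygen, so the nucleophilic diazo carbon of 12 adds to C3 and not to the vinylogous-ester carbonyl C1; in the β-oxido diazonium species the methoxy-substituted sp2 carbon C4 shifts from C3 to the diazonium carbon with loss of N2, which inserts the acyl-bearing carbon between C3 and C4 and gives the six-membered 2-acyl-1,3-dione, which enolises to 13. The closest known reaction type is the Lewis-acid-promoted one-carbon homologation of cyclic ketones with α-diazo carbonyl compounds (Tiffeneau–Demjanov/Buchner–Curtius–Schlotterbeck type), in which sp2 groups migrate in preference to alkyl groups. No ring is closed: the five-membered ring grows by one carbon through a 1,2-shift. No stereocentre is formed, since the inserted carbon becomes sp2 on enolisation, and the quaternary carbon and the acyl α-carbon are spectators that keep their configuration. The step needs selectivity between the two ring carbonyls and between the two possible migrating groups; the first rests on chelation and on the low electrophilicity of the vinylogous-ester carbonyl, the second on the oxygen donor on the migrating carbon against a quaternary sp3 carbon that carries a second acyl group. Because the acyl group arrives with the new ring atom, no intermediate exists in which the two flanks of the quaternary carbon become equivalent, so the configuration from step 2 is carried into the acyl/alkyl difference of the target.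

Step 9
Reactants: 13 (6S)-5-hydroxy-3-methoxy-6-methyl-4-[(2R)-2-methylbutanoyl]-6-(3-methylbut-2-en-1-yl)cyclohexa-2,4-dien-1-one
Product: 14 (6R)-3,5-dihydroxy-6-methyl-2-[(2R)-2-methylbutanoyl]-6-(3-methylbut-2-en-1-yl)cyclohexa-2,4-dien-1-one
Conditions: 1 M HCl (aq), THF, rt
Reagents that add atoms: water, O
Why: Acid-catalysed hydrolysis of the vinylogous methyl ester (water adds to the methoxy-bearing carbon, methanol leaves) frees the β-triketone; no stereocentre is touched and no symmetric tautomer exists because C2 carries the acyl group and C4 only hydrogen.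

Step 10
Reactants: 15 (S)-(−)-limonene
Product: 17 (3S)-6-oxo-3-(prop-1-en-2-yl)heptanal, via limonene ozonide 16 (not isolated)
Conditions: O3 (1.0 equiv), CH2Cl2, −78 °C; then Me2S, −78 °C → rt
Reagents that add atoms: ozone, [O-][O+]=O
Why: Ozonolysis with reductive work-up; one equivalent of ozone is consumed by the electron-richer trisubstituted ring alkene before the 1,1-disubstituted isopropenyl group, and the stereocentre is not involved.

Step 11
Reactants: 17 (3S)-6-oxo-3-(prop-1-en-2-yl)heptanal
Product: 18 (5R)-2-methyl-5-(prop-1-en-2-yl)cyclopent-1-ene-1-carbaldehyde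
Conditions: piperidine, AcOH, benzene, reflux (Dean–Stark)
Reagents that add atoms: none
Why: Intramolecular aldol condensation through the aldehyde enamine (attack on the methyl ketone closes the five-membered ring, dehydration follows); the stereocentre is carried over from limonene.

Step 12
Reactants: 18 (5R)-2-methyl-5-(prop-1-en-2-yl)cyclopent-1-ene-1-carbaldehyde
Product: 19 [(5R)-2-methyl-5-(prop-1-en-2-yl)cyclopent-1-en-1-yl]methanol
Conditions: NaBH4, CeCl3·7H2O, MeOH, 0 °C
Reagents that add atoms: none
Why: Luche 1,2-reduction of the enal to the allylic alcohol.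

Step 13
Reactants: 19 [(5R)-2-methyl-5-(prop-1-en-2-yl)cyclopent-1-en-1-yl]methanol
Product: 20 [(1S,2R,5S)-5-methyl-2-(prop-1-en-2-yl)-6-oxabicyclo[3.1.0]hexan-1-yl]methanol
Conditions: VO(acac)2 (cat.), t-BuOOH, CH2Cl2, 0 °C → rt
Reagents that add atoms: tert-butyl hydroperoxide, CC(C)(C)OO
Why: Hydroxyl-directed vanadium epoxidation acts only on the allylic-alcohol alkene and should deliver oxygen to the ring face opposite to the neighbouring isopropenyl group, which sets the oxygen-bearing carbon.

Step 14
Reactants: 20 [(1S,2R,5S)-5-methyl-2-(prop-1-en-2-yl)-6-oxabicyclo[3.1.0]hexan-1-yl]methanol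
Product: 21 (1S,2S,3S)-2-(hydroxymethyl)-1-methyl-3-(prop-1-en-2-yl)cyclopentan-1-ol
Conditions: Red-Al, THF, 0 °C → rt
Reagents that add atoms: none
Why: Red-Al opening of a 2,3-epoxy alcohol: the alkoxyaluminate delivers hydride within the molecule to the epoxide carbon that bears the CH2O group, with inversion, so CH2OH ends cis to the tertiary OH and trans to isopropenyl.

Step 15
Reactants: 21 (1S,2S,3S)-2-(hydroxymethyl)-1-methyl-3-(prop-1-en-2-yl)cyclopentan-1-ol
Product: 22 (1R,2S,5S)-2-hydroxy-2-methyl-5-(prop-1-en-2-yl)cyclopentane-1-carbaldehyde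
Conditions: TEMPO (cat.), PhI(OAc)2, CH2Cl2, rt
Reagents that add atoms: none
Why: TEMPO/PhI(OAc)2 oxidation of the primary alcohol (the tertiary alcohol cannot react) gives the β-hydroxy aldehyde, whose α-carbon already has the thermodynamically preferred configuration (CHO trans to both neighbouring carbon substituents); it is used without chromatography.

Step 16
Reactants: 14 (6R)-3,5-dihydroxy-6-methyl-2-[(2R)-2-methylbutanoyl]-6-(3-methylbut-2-en-1-yl)cyclohexa-2,4-dien-1-one; 22 (1R,2S,5S)-2-hydroxy-2-methyl-5-(prop-1-en-2-yl)cyclopentane-1-carbaldehyde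
Product: 24 (6R)-3,5-dihydroxy-4-{[(1R,2S,5S)-2-hydroxy-2-methyl-5-(prop-1-en-2-yl)cyclopentyl]methyl}-6-methyl-2-[(2R)-2-methylbutanoyl]-6-(3-methylbut-2-en-1-yl)cyclohexa-2,4-dien-1-one (target), via alkylidene trione 23 (not isolated)
Conditions: Hantzsch ester (1.2 equiv), L-proline (10 mol %), CH2Cl2, rt
Reagents that add atoms: none
Why: Three-component reductive alkylation: Knoevenagel condensation at C4 of 14, the only free nucleophilic ring carbon, then conjugate hydride transfer from the Hantzsch ester to the alkylidene 23, gives the CH2 link without touching a stereocentre.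

Compound list
1 | 2-methylcyclopentane-1,3-dione | CC1C(=O)CCC1=O | starting material
2 | 1-bromo-3-methylbut-2-ene (prenyl bromide) | CC(C)=CCBr | starting material
3 | 2-methyl-2-(3-methylbut-2-en-1-yl)cyclopentane-1,3-dione | CC(C)=CCC1(C)C(=O)CCC1=O | intermediate
4 | (2R,3R)-3-hydroxy-2-methyl-2-(3-methylbut-2-en-1-yl)cyclopentan-1-one | CC(C)=CC[C@@]1(C)C(=O)CC[C@H]1O | intermediate
5 | (2R,3R)-2-methyl-2-(3-methylbut-2-en-1-yl)-3-(triethylsilyloxy)cyclopentan-1-one | CC(C)=CC[C@@]1(C)C(=O)CC[C@H]1O[Si](CC)(CC)CC | intermediate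
6 | (2R,3R)-5-hydroxy-2-methyl-2-(3-methylbut-2-en-1-yl)-3-(triethylsilyloxy)cyclopentan-1-one (C5 epimers) | CC(C)=CC[C@@]1(C)C(=O)C(O)C[C@H]1O[Si](CC)(CC)CC | intermediate
7 | (2R,3R)-3,5-dihydroxy-2-methyl-2-(3-methylbut-2-en-1-yl)cyclopentan-1-one (C5 epimers) | CC(C)=CC[C@@]1(C)C(=O)C(O)C[C@H]1O | intermediate
8 | (2R)-4-hydroxy-2-methyl-2-(3-methylbut-2-en-1-yl)cyclopent-4-ene-1,3-dione | CC(C)=CC[C@@]1(C)C(=O)C(O)=CC1=O | intermediate
9 | (2R)-4-methoxy-2-methyl-2-(3-methylbut-2-en-1-yl)cyclopent-4-ene-1,3-dione | CC(C)=CC[C@@]1(C)C(=O)C(OC)=CC1=O | intermediate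
10 | (R)-2-methylbutanoic acid | CC[C@@H](C)C(=O)O | starting material
11 | (R)-2-methylbutanoyl chloride | CC[C@@H](C)C(=O)Cl | intermediate
12 | (R)-1-diazo-3-methylpentan-2-one | CC[C@@H](C)C(=O)C=[N+]=[N-] | intermediate
13 | (6S)-5-hydroxy-3-methoxy-6-methyl-4-[(2R)-2-methylbutanoyl]-6-(3-methylbut-2-en-1-yl)cyclohexa-2,4-dien-1-one | COC1=CC(=O)[C@@](C)(CC=C(C)C)C(O)=C1C(=O)[C@H](C)CC | intermediate
14 | (6R)-3,5-dihydroxy-6-methyl-2-[(2R)-2-methylbutanoyl]-6-(3-methylbut-2-en-1-yl)cyclohexa-2,4-dien-1-one | CC[C@@H](C)C(=O)C1=C(O)C=C(O)[C@@](C)(CC=C(C)C)C1=O | intermediate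
15 | (S)-(−)-limonene | C=C(C)[C@H]1CCC(C)=CC1 | starting material
16 | limonene 1,2-ozonide (1,2,4-trioxolane, mixture at the new centres) | C=C(C)[C@H]1CCC2(C)OOC(C1)O2 | intermediate
17 | (3S)-6-oxo-3-(prop-1-en-2-yl)heptanal | C=C(C)[C@H](CC=O)CCC(C)=O | intermediate
18 | (5R)-2-methyl-5-(prop-1-en-2-yl)cyclopent-1-ene-1-carbaldehyde | C=C(C)[C@H]1CCC(C)=C1C=O | intermediate
19 | [(5R)-2-methyl-5-(prop-1-en-2-yl)cyclopent-1-en-1-yl]methanol | C=C(C)[C@H]1CCC(C)=C1CO | intermediate
20 | [(1S,2R,5S)-5-methyl-2-(prop-1-en-2-yl)-6-oxabicyclo[3.1.0]hexan-1-yl]methanol | C=C(C)[C@H]1CC[C@]2(C)O[C@]12CO | intermediate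
21 | (1S,2S,3S)-2-(hydroxymethyl)-1-methyl-3-(prop-1-en-2-yl)cyclopentan-1-ol | C=C(C)[C@H]1CC[C@](C)(O)[C@@H]1CO | intermediate
22 | (1R,2S,5S)-2-hydroxy-2-methyl-5-(prop-1-en-2-yl)cyclopentane-1-carbaldehyde | C=C(C)[C@H]1CC[C@](C)(O)[C@@H]1C=O | intermediate
23 | Knoevenagel alkylidene of 14 and 22 (alkene geometry open) | C=C(C)[C@H]1CC[C@](C)(O)[C@@H]1C=C1C(=O)C(C(=O)[C@H](C)CC)=C(O)[C@](C)(CC=C(C)C)C1=O | intermediate
24 | (6R)-3,5-dihydroxy-4-{[(1R,2S,5S)-2-hydroxy-2-methyl-5-(prop-1-en-2-yl)cyclopentyl]methyl}-6-methyl-2-[(2R)-2-methylbutanoyl]-6-(3-methylbut-2-en-1-yl)cyclohexa-2,4-dien-1-one | C=C(C)[C@H]1CC[C@](C)(O)[C@@H]1CC1=C(O)[C@@](C)(CC=C(C)C)C(=O)C(C(=O)[C@H](C)CC)=C1O | target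

Total step count: 16. Longest linear sequence: 9 steps (1–6, 8, 9, 16).

Steps most likely to fail

Step 8 (attack at the wrong ring carbonyl, collapse of the diazonium alkoxide to an epoxide instead of the 1,2-shift, or O-alkylation of the acidic product by the diazoketone). The two events can be separated with known chemistry. Setting out from 9 and 12, base-catalysed aldol-type addition of the diazo carbon to the C3 carbonyl (DBU, MeCN, 0 °C) would give (5S)-4-[(3R)-1-diazo-3-methyl-2-oxopentyl]-4-hydroxy-3-methoxy-5-methyl-5-(3-methylbut-2-en-1-yl)cyclopent-2-en-1-one F1. Rh2(OAc)4 (1 mol %) in CH2Cl2 then forms the rhodium carbenoid, to which the methoxy-substituted sp2 carbon shifts (the known ring enlargement of 1-hydroxycycloalkyl diazo carbonyl compounds), and the route is rejoined at 13.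

Step 14 (hydride delivered to the methyl-bearing epoxide carbon, or no opening of the fully substituted epoxide). The bond to be broken is turned into a C–O bond α to a carbonyl. Setting out from 20, TEMPO/PhI(OAc)2 in MeCN–water would give (1R,2R,5S)-5-methyl-2-(prop-1-en-2-yl)-6-oxabicyclo[3.1.0]hexane-1-carboxylic acid F2, and TMSCHN2 its methyl ester F3. SmI2 (THF, N,N-dimethylaminoethanol) then cleaves the α-C–O bond of the epoxy ester to methyl (1R,2S,5S)-2-hydroxy-2-methyl-5-(prop-1-en-2-yl)cyclopentane-1-carboxylate F4, whose enolisable α-carbon is equilibrated to the isomer trans to both carbon neighbours. DIBAL-H at −78 °C reduces F4 to 22, so steps 14 and 15 are bypassed.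

Step 16 (retro-aldol opening or β-elimination of the β-hydroxy aldehyde under amine catalysis, or tautomerisation of the alkylidene before hydride transfer). The tertiary alcohol is carried as a silyl ether through the C–C bond formation. Setting out from 21, TESOTf/2,6-lutidine would give the bis(triethylsilyl) ether F5, and Swern conditions oxidise its primary TES ether directly to the O-TES aldehyde F6. Reductive alkylation of 14 with F6 (Hantzsch ester, L-proline) gives the O-TES ether of the target F7, and HF·pyridine in THF returns to 24.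

Further compounds
F1 | step 8 | (5S)-4-[(3R)-1-diazo-3-methyl-2-oxopentyl]-4-hydroxy-3-methoxy-5-methyl-5-(3-methylbut-2-en-1-yl)cyclopent-2-en-1-one (carbinol epimers) | CC(C)=CC[C@@]1(C)C(O)(C(=[N+]=[N-])C(=O)[C@H](C)CC)C(OC)=CC1=O
F2 | step 14 | (1R,2R,5S)-5-methyl-2-(prop-1-en-2-yl)-6-oxabicyclo[3.1.0]hexane-1-carboxylic acid | C=C(C)[C@H]1CC[C@]2(C)O[C@]12C(=O)O
F3 | step 14 | methyl (1R,2R,5S)-5-methyl-2-(prop-1-en-2-yl)-6-oxabicyclo[3.1.0]hexane-1-carboxylate | C=C(C)[C@H]1CC[C@]2(C)O[C@]12C(=O)OC
F4 | step 14 | methyl (1R,2S,5S)-2-hydroxy-2-methyl-5-(prop-1-en-2-yl)cyclopentane-1-carboxylate | C=C(C)[C@H]1CC[C@](C)(O)[C@@H]1C(=O)OC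
F5 | step 16 | bis(triethylsilyl) ether of 21 | C=C(C)[C@H]1CC[C@](C)(O[Si](CC)(CC)CC)[C@@H]1CO[Si](CC)(CC)CC
F6 | step 16 | (1R,2S,5S)-2-methyl-5-(prop-1-en-2-yl)-2-(triethylsilyloxy)cyclopentane-1-carbaldehyde | C=C(C)[C@H]1CC[C@](C)(O[Si](CC)(CC)CC)[C@@H]1C=O
F7 | step 16 | O-triethylsilyl ether of 24 at the tertiary alcohol | C=C(C)[C@H]1CC[C@](C)(O[Si](CC)(CC)CC)[C@@H]1CC1=C(O)[C@@](C)(CC=C(C)C)C(=O)C(C(=O)[C@H](C)CC)=C1O
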